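## The problem

Target 25 is a trans-2-aryl-3-hydroxymethyl-2,3-dihydrobenzofuran (numbered O1, C2, C3, C3a, C4–C7, C7a). Benzo ring A is fused to dihydrofuran ring B across C3a–C7a, C2 carries the 4-hydroxy-3,5-dimethoxyphenyl ring C, and ring A carries O1 on C7a, a methoxy group on C7 and an (E)-propenoic acid on C5. Ring A is thus 1,2,3,5-tetrasubstituted with two adjacent oxygens, and placing these substituents without regiochemical ambiguity is the constitutional problem. The only stereocentres are C2 (S) and C3 (R), adjacent and trans. No resident centre can induce them, so the absolute sense must come from an auxiliary or catalyst; once both are set in an open chain (C2 oxygen and C3 aryl syn), they become the trans ring if ring B is closed without touching either centre. The C2–O1 bond is a benzylic aryl ether para to the oxygens of ring C: acid can ionise it, base can open it through a quinone methide once the ring C phenol is free, and hydrogenolysis cleaves it. The propenoic acid excludes a final hydrogenation, so the phenol, primary alcohol and acid need protecting groups that leave under mild, non-reductive conditions. The enabling feature is the vicinal oxygen pair on C7a and C7: a C7–C7a aryne takes a nucleophile on one carbon and an electrophile on the other, an oxygen tethered through C2–C3–C3a can reach only C7a, and because C5 is para to C7a the aryne precursor can be a simple 4-fluorobenzaldehyde derivative.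

## Retrosynthesis

**25 ⇒ 24 ⇒ 21 + 22.** The last cut is the acetal C–O bond of the methoxymethyl ether in 24; before it, the Cα=Cβ bond of the side chain is cut to aldehyde 21 and malonic acid 22 (Knoevenagel–Doebner). A Heck coupling on a C5 halide would be as direct, but a second halogen on ring A would not survive the aryne chemistry below, and a Wittig ester would add a hydrolysis. The ring C phenol stays masked during the hot amine step, because a free para-hydroxybenzyl aryl ether could open ring B by quinone methide formation. A methoxymethyl ether is preferred to a benzyl ether because hydrogenolysis is excluded by the alkene and by C2–O1, whereas dilute aqueous acid suffices here. The forward steps must give the E acid and must not ionise C2.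

**21 ⇒ 20 ⇒ 19.** Aldehyde 21 comes from 20 by hydrolysis of two acid-labile groups (trityl ether and dioxolane), and 20 from phenol 19 by O-methylation. This exposes a free C7 hydroxyl, which is what an aryl anion delivers after borylation and oxidation. The hydrolysis must spare the aryl methoxymethyl ether, which needs stronger acid than the other two groups.

**19 ⇒ 14 (key disconnection).** Two bonds on adjacent ring A carbons are cut, O1–C7a and C7–O, leading to fluoroarene 14 through aryne 16. Two neighbouring cuts were weighed:
- Cutting C2–O1 (a phenol displacing an activated benzylic alcohol) makes the bond at the ionisation-prone C2 and risks the stereocentre.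
- Cutting only O1–C7a by metal-catalysed C–O coupling needs a ring A fragment that already carries the C7 oxygen beside a halogen.

The aryne cut leaves C2–O intact and brings in both ring A oxygens at once. Precursor 14 has only fluorine on the future C7a and a masked aldehyde on C5, and traces back to commercial 1. The forward reaction must lithiate only ortho to fluorine, add the alkoxide only at C7a, and keep aryllithium 17 alive until the borate arrives. Two protecting groups are chosen for this step:
- The primary hydroxyl is a trityl ether. A silyl ether could migrate to the neighbouring alkoxide, and the freed primary alkoxide would close a five-membered ring of its own.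
- The ring C phenol is a methoxymethyl ether flanked by two methoxy groups, so it has no ortho hydrogen to lithiate.

**14 ⇒ 13 ⇒ 12.** Trityl ether 14 comes from diol 13 by selective protection of the primary hydroxyl, and 13 from aldol adduct 12 by reductive removal of the auxiliary. No skeletal bond is cut. The requirement is that the base-sensitive α-aryl aldol adduct does not fragment.

**12 ⇒ 8 + 10 (and 10 ⇒ 9).** The C2–C3 bond is cut by an auxiliary-controlled syn aldol between imide 8 and aldehyde 10, the methoxymethyl ether of syringaldehyde 9. This one step sets both stereocentres, with absolute control from oxazolidinone 6, and the syn adduct is the one that maps onto the trans ring. Routes that set the centres separately would be longer. The forward step needs Z-enolate 11 and a closed transition state.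

**8 ⇒ 5 + 6; 5 ⇒ 4 ⇒ 2 + 3; 2 ⇒ 1.** The imide N–C(O) bond is cut to arylacetic acid 5 and auxiliary 6. The aryl–CH2 bond of 5 is cut to bromide 2 and tert-butyl acetate 3 (palladium-catalysed enolate arylation, then hydrolysis of ester 4). Bromide 2 is the dioxolane of commercial 1. The bromine of 1 marks the future C3a, its fluorine the future C7a and its formyl group the future C5, so the whole ring A pattern is bought. The acetal means the ester must be cleaved by base, not by acid.

## Roads not taken

Alternative 1: Ring A is removed entirely by cutting C7a–C3a, C4–C5 and C5–C6. The precursor is pentacarbonylchromium carbene complex A2, whose carbene carbon bears a 1-methoxyvinyl group and, as its alkoxy group, the oxygen of homopropargylic alcohol A3. On warming, the tethered alkyne and one CO insert (intramolecular Dötz benzannulation), closing ring A and ring B together to give hydroquinone monoether A1.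
- Merits: three C–C bonds and two rings form in one operation. The positions of O1 and the C7 methoxy group are fixed by the carbene, and C2 and C3 are not touched. In bond-forming power per step this road is better than the chosen one.
- Weak points: A1 carries a hydroxyl on C5 where the target has carbon, so sulfonylation and a Heck-type vinylation must follow, and the electron-rich hydroquinone monoether is prone to oxidation. A2 requires attaching the hindered secondary benzylic alcohol A3 to a chromium acyl, with stoichiometric chromium. The two-atom tether between oxygen and alkyne is short for the insertion. A3 needs an enantio- and diastereoselective propargylation that is no easier than an aldol.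
- Comparison: the chosen plan forms fewer bonds in its key step (14 to 19). Against that it uses only catalytic palladium, takes both stereocentres from an aldol of predictable sense, and has the C5 carbon in place from the start.

Alternative 2: The C3–C3a bond is cut. The precursor is (2S)-flavanone A5, and a trivalent iodine oxidant under strongly acidic orthoester conditions attacks C3 of its enol ether. The ring A carbon then migrates from the carbonyl carbon to C3, and the former carbonyl carbon leaves the ring as the methyl ester of A4.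
- Merits: the flavanone skeleton is assembled in two classical steps, the contraction gives the trans ester, the ester is one reduction from the hydroxymethyl group, and the C5 bromide is one Heck coupling from the side chain. In step count this road is probably shorter than the chosen one.
- Weak points: 2-arylchromanones with a donor-substituted aryl group racemise by reversible ring opening in acid or base, and the contraction runs in strong acid, so the single stereocentre that relays to C3 is at risk. Migration of ring C from C2 to C3 competes and is favoured by donors on ring C, which is why the phenol must be carried as a mesylate. Its later removal needs a strong nucleophile or base on a molecule that then holds an ester or acid.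
- Comparison: the chosen plan is longer, but its absolute and relative configuration come from an auxiliary-controlled aldol, and no step places positive charge at or next to C2.

Alternative 3: Ring A is again built, here by cutting C3a–C4 and C7a–C7. Silyl ketene acetal A7, made from trans lactone A9, adds across C6 and C3 of methyl 3-bromocoumalate A8. Loss of CO2 and of the silanol aromatises the adduct to bromo ester A6.
- Merits: the route is convergent, the regiochemistry follows from the polarity of the two partners, and the stereocentres sit in a simple lactone that the cycloaddition does not touch. In that last respect it equals the chosen plan.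
- Weak points: A6 has bromine where the C7 methoxy group belongs and an ester where the aldehyde level is needed. A C–O coupling at a position flanked by O1 and a reduction and re-oxidation at C5 must follow, about three extra operations. The cycloaddition of a hindered ketene acetal with a 3-bromopyrone relies on polarisation alone, and the sensitive ketene acetal must be made from a lactone with an acidic benzylic position nearby.
- Comparison: the chosen plan delivers the C7 oxygen in the ring-forming step and carries C5 at the aldehyde level throughout, so its endgame from 19 is shorter.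

Key step: step 9

Assumption (chemistry): compounds 1, 3, 6, 9 and 22 and all reagents are commercial. The ring C phenol is carried as a methoxymethyl ether, the primary alcohol as a trityl ether and the C5 aldehyde as a dioxolane throughout.

## Route

Step 1
Reactants: 1 3-bromo-4-fluorobenzaldehyde
Product: 2 2-(3-bromo-4-fluorophenyl)-1,3-dioxolane
Conditions: HOCH2CH2OH, p-TsOH·H2O (cat.), toluene, reflux, Dean–Stark
Reagents that add atoms: ethylene glycol, OCCO
Why: Acid-catalysed acetalisation with azeotropic removal of water; the dioxolane shields the aldehyde from the enolates, hydrides and lithium amides used later.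

Step 2
Reactants: 2 2-(3-bromo-4-fluorophenyl)-1,3-dioxolane; 3 tert-butyl acetate
Product: 4 tert-butyl 2-[5-(1,3-dioxolan-2-yl)-2-fluorophenyl]acetate
Conditions: LiN(SiMe3)2, Pd(dba)2 (cat.), P(t-Bu)3 (cat.), toluene, rt
Reagents that add atoms: none
Why: Palladium-catalysed α-arylation of an ester enolate: zerovalent palladium inserts into C–Br (C–F is inert), the lithium enolate of 3 transmetalates and reductive elimination forms the aryl–CH2 bond; the tert-butyl group suppresses Claisen self-condensation.

Step 3
Reactants: 4 tert-butyl 2-[5-(1,3-dioxolan-2-yl)-2-fluorophenyl]acetate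
Product: 5 2-[5-(1,3-dioxolan-2-yl)-2-fluorophenyl]acetic acid
Conditions: KOH, MeOH/H2O, 65 °C; then 1 M HCl to pH 4, 0 °C
Reagents that add atoms: potassium hydroxide, [K+].[OH-]
Why: Saponification; the acetal forbids the usual acidolysis of a tert-butyl ester, but an ester of an unbranched acetic acid is still open to hydroxide on heating, and the acetal is inert to base and to a brief cold acidification to pH 4.

Step 4
Reactants: 5 2-[5-(1,3-dioxolan-2-yl)-2-fluorophenyl]acetic acid; 6 (S)-4-benzyloxazolidin-2-one
Product: 8 (S)-4-benzyl-3-{2-[5-(1,3-dioxolan-2-yl)-2-fluorophenyl]acetyl}oxazolidin-2-one, via mixed pivalic anhydride 7 (not isolated)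
Conditions: t-BuCOCl, Et3N, THF, −20 °C; then LiCl, 6, rt
Reagents that add atoms: none
Why: N-acylation of the oxazolidinone through a mixed anhydride; the auxiliary attacks the less hindered carbonyl of 7 under LiCl/amine activation, and the non-acidic conditions keep the acetal.

Step 5
Reactants: 9 syringaldehyde
Product: 10 3,5-dimethoxy-4-(methoxymethoxy)benzaldehyde
Conditions: MeOCH2Cl, i-Pr2NEt, CH2Cl2, 0 °C → rt
Reagents that add atoms: chloromethyl methyl ether, COCCl
Why: O-alkylation of the phenol (Williamson type); the methoxymethyl ether is stable to all bases of the route and, flanked by two methoxy groups, offers no ortho hydrogen for lithiation.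

Step 6
Reactants: 8 (S)-4-benzyl-3-{2-[5-(1,3-dioxolan-2-yl)-2-fluorophenyl]acetyl}oxazolidin-2-one; 10 3,5-dimethoxy-4-(methoxymethoxy)benzaldehyde
Product: 12 (S)-4-benzyl-3-{(2S,3S)-2-[5-(1,3-dioxolan-2-yl)-2-fluorophenyl]-3-[3,5-dimethoxy-4-(methoxymethoxy)phenyl]-3-hydroxypropanoyl}oxazolidin-2-one, via Z dibutylboron enolate 11 (not isolated)
Conditions: n-Bu2BOTf, i-Pr2NEt, CH2Cl2, −78 → 0 °C; 10, −78 → 0 °C; then pH 7 buffer, MeOH, 30% H2O2, 0 °C
Reagents that add atoms: none
Why: Evans syn aldol: soft enolisation gives Z-enolate 11, which reacts through a closed Zimmerman–Traxler chair with the auxiliary carbonyl turned away from the enolate oxygen, so the aldehyde adds to the face opposite the benzyl group. This sets both stereocentres as the (2S,3S) syn adduct, the same sense as the known propionyl/benzaldehyde case with this auxiliary.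

Step 7
Reactants: 12 (S)-4-benzyl-3-{(2S,3S)-2-[5-(1,3-dioxolan-2-yl)-2-fluorophenyl]-3-[3,5-dimethoxy-4-(methoxymethoxy)phenyl]-3-hydroxypropanoyl}oxazolidin-2-one
Product: 13 (1S,2R)-2-[5-(1,3-dioxolan-2-yl)-2-fluorophenyl]-1-[3,5-dimethoxy-4-(methoxymethoxy)phenyl]propane-1,3-diol
Conditions: LiBH4, THF, H2O (1 equiv), 0 °C
Reagents that add atoms: none
Why: Reductive cleavage of the N-acyl oxazolidinone; hydride attacks the exocyclic carbonyl, neither stereocentre is touched (the descriptor at C2 changes only because CH2OH ranks below the carbinol carbon), and auxiliary 6 is recovered.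

Step 8
Reactants: 13 (1S,2R)-2-[5-(1,3-dioxolan-2-yl)-2-fluorophenyl]-1-[3,5-dimethoxy-4-(methoxymethoxy)phenyl]propane-1,3-diol
Product: 14 (1S,2R)-2-[5-(1,3-dioxolan-2-yl)-2-fluorophenyl]-1-[3,5-dimethoxy-4-(methoxymethoxy)phenyl]-3-(triphenylmethoxy)propan-1-ol
Conditions: Ph3CCl, Et3N, DMAP (cat.), CH2Cl2, rt
Reagents that add atoms: trityl chloride, ClC(c1ccccc1)(c1ccccc1)c1ccccc1
Why: Selective tritylation of the primary hydroxyl on steric grounds; the trityl group cannot migrate to the neighbouring alkoxide in step 9 and leaves together with the acetal in step 11.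

Step 9
Reactants: 14 (1S,2R)-2-[5-(1,3-dioxolan-2-yl)-2-fluorophenyl]-1-[3,5-dimethoxy-4-(methoxymethoxy)phenyl]-3-(triphenylmethoxy)propan-1-ol
Product: 19 (2S,3R)-2-[3,5-dimethoxy-4-(methoxymethoxy)phenyl]-5-(1,3-dioxolan-2-yl)-3-[(triphenylmethoxy)methyl]-2,3-dihydrobenzofuran-7-ol, via dilithiated fluoroarene 15 (not isolated), via aryne alkoxide 16 (not isolated), via C7 aryllithium 17 (not isolated), via lithium aryltrimethoxyborate 18 (not isolated)
Conditions: lithium 2,2,6,6-tetramethylpiperidide (2.5 equiv, from 2,2,6,6-tetramethylpiperidine and n-BuLi), THF, −78 → −30 °C; B(OMe)3, −78 °C → rt; then 30% H2O2, 0 °C → rt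
Reagents that add atoms: hydrogen peroxide, OO
Why: Lithium 2,2,6,6-tetramethylpiperidide first removes the hydroxyl proton of 14 and then the only ring proton ortho to fluorine (C7–H, the other ortho position C3a being substituted) to give 15, which on warming loses LiF to the C7–C7a aryne 16. The lithium alkoxide on C2 adds to C7a of the in-plane aryne bond in a 5-exo-dig closure of ring B (O1–C7a), the only addition the three-atom tether through C3 and C3a allows, and leaves the carbanion on C7 as aryllithium 17, stabilised by the adjacent O1. Trimethyl borate is added only after the cyclisation, because an earlier borate would intercept 15 before fluoride loss; it converts 17 into borate 18, and peroxide then shifts the aryl group from boron to oxygen to give the C7 phenol 19 (C7–O). The closest known reaction type is the capture of an aryne by a tethered alkoxide or amide followed by quenching of the new aryl anion with an electrophile, combined with the standard borylation–oxidation of an aryllithium. No stereocentre is formed: neither the C2–O bond nor any bond at C3 is broken, so the syn open chain becomes the trans ring with retention and the electron-rich benzylic C2 is never ionised. The step needs site-selective lithiation (secured by fluorine as the strongest acidifying group and by the blocked C3a), regioselective addition (secured by the tether) and selection among oxygen nucleophiles (secured by the non-migrating trityl ether). The hindered amide is a poor nucleophile towards 16 and the amine it leaves is a slow proton donor, so intramolecular capture and survival of 17 until the borate quench are expected.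

Step 10
Reactants: 19 (2S,3R)-2-[3,5-dimethoxy-4-(methoxymethoxy)phenyl]-5-(1,3-dioxolan-2-yl)-3-[(triphenylmethoxy)methyl]-2,3-dihydrobenzofuran-7-ol
Product: 20 (2S,3R)-2-[3,5-dimethoxy-4-(methoxymethoxy)phenyl]-5-(1,3-dioxolan-2-yl)-7-methoxy-3-[(triphenylmethoxy)methyl]-2,3-dihydrobenzofuran
Conditions: MeI, K2CO3, DMF, rt
Reagents that add atoms: iodomethane, CI
Why: Williamson O-methylation of the only acidic hydroxyl in the molecule; carbonate conditions leave the acetal, the trityl ether and both stereocentres alone.

Step 11
Reactants: 20 (2S,3R)-2-[3,5-dimethoxy-4-(methoxymethoxy)phenyl]-5-(1,3-dioxolan-2-yl)-7-methoxy-3-[(triphenylmethoxy)methyl]-2,3-dihydrobenzofuran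
Product: 21 (2S,3R)-2-[3,5-dimethoxy-4-(methoxymethoxy)phenyl]-3-(hydroxymethyl)-7-methoxy-2,3-dihydrobenzofuran-5-carbaldehyde
Conditions: AcOH/THF/H2O (3:1:1), 45 °C
Reagents that add atoms: water, O
Why: Mild acid hydrolysis: the trityl ether (via the trityl cation) and the dioxolane of an electron-rich benzaldehyde both cleave in aqueous acetic acid, whereas the aryl methoxymethyl ether needs stronger acid and the medium is too weak to ionise C2–O1.

Step 12
Reactants: 21 (2S,3R)-2-[3,5-dimethoxy-4-(methoxymethoxy)phenyl]-3-(hydroxymethyl)-7-methoxy-2,3-dihydrobenzofuran-5-carbaldehyde; 22 malonic acid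
Product: 24 (E)-3-[(2S,3R)-2-[3,5-dimethoxy-4-(methoxymethoxy)phenyl]-3-(hydroxymethyl)-7-methoxy-2,3-dihydrobenzofuran-5-yl]prop-2-enoic acid, via arylidenemalonic acid 23 (not isolated)
Conditions: pyridine, piperidine (cat.), 90 °C
Reagents that add atoms: none
Why: Knoevenagel–Doebner condensation: amine-catalysed condensation gives 23, which decarboxylates in hot pyridine to the thermodynamically preferred E acid; the ring C phenol is still protected, so the basic medium cannot open ring B through a quinone methide.

Step 13
Reactants: 24 (E)-3-[(2S,3R)-2-[3,5-dimethoxy-4-(methoxymethoxy)phenyl]-3-(hydroxymethyl)-7-methoxy-2,3-dihydrobenzofuran-5-yl]prop-2-enoic acid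
Product: 25 (E)-3-[(2S,3R)-2-(4-hydroxy-3,5-dimethoxyphenyl)-3-(hydroxymethyl)-7-methoxy-2,3-dihydrobenzofuran-5-yl]prop-2-enoic acid
Conditions: 2 M aq. HCl, THF, 40 °C
Reagents that add atoms: none
Why: Acid hydrolysis of the aryl methoxymethyl acetal in an alcohol-free medium (no esterification of the acid); the dilute acid and low temperature should leave C2–O1 intact, and any reversible opening would reclose to the more stable trans ring.

## Compound list

1 | 3-bromo-4-fluorobenzaldehyde | O=Cc1ccc(F)c(Br)c1 | starting material
2 | 2-(3-bromo-4-fluorophenyl)-1,3-dioxolane | Fc1ccc(C2OCCO2)cc1Br | intermediate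
3 | tert-butyl acetate | CC(=O)OC(C)(C)C | starting material
4 | tert-butyl 2-[5-(1,3-dioxolan-2-yl)-2-fluorophenyl]acetate | CC(C)(C)OC(=O)Cc1cc(C2OCCO2)ccc1F | intermediate
5 | 2-[5-(1,3-dioxolan-2-yl)-2-fluorophenyl]acetic acid | OC(=O)Cc1cc(C2OCCO2)ccc1F | intermediate
6 | (S)-4-benzyloxazolidin-2-one | O=C1N[C@@H](Cc2ccccc2)CO1 | starting material
7 | mixed anhydride of 5 with pivalic acid (formed and consumed in step 4) | CC(C)(C)C(=O)OC(=O)Cc1cc(C2OCCO2)ccc1F | intermediate
8 | (S)-4-benzyl-3-{2-[5-(1,3-dioxolan-2-yl)-2-fluorophenyl]acetyl}oxazolidin-2-one | O=C1OC[C@H](Cc2ccccc2)N1C(=O)Cc1cc(C2OCCO2)ccc1F | intermediate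
9 | syringaldehyde (4-hydroxy-3,5-dimethoxybenzaldehyde) | COc1cc(C=O)cc(OC)c1O | starting material
10 | 3,5-dimethoxy-4-(methoxymethoxy)benzaldehyde | COCOc1c(OC)cc(C=O)cc1OC | intermediate
11 | (Z)-di-n-butylboron enolate of 8 (formed and consumed in step 6) | CCCCB(CCCC)O/C(=C\c1cc(C2OCCO2)ccc1F)N1[C@@H](Cc2ccccc2)COC1=O | intermediate
12 | (S)-4-benzyl-3-{(2S,3S)-2-[5-(1,3-dioxolan-2-yl)-2-fluorophenyl]-3-[3,5-dimethoxy-4-(methoxymethoxy)phenyl]-3-hydroxypropanoyl}oxazolidin-2-one | COCOc1c(OC)cc([C@@H](O)[C@@H](C(=O)N2[C@@H](Cc3ccccc3)COC2=O)c2cc(C3OCCO3)ccc2F)cc1OC | intermediate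
13 | (1S,2R)-2-[5-(1,3-dioxolan-2-yl)-2-fluorophenyl]-1-[3,5-dimethoxy-4-(methoxymethoxy)phenyl]propane-1,3-diol | COCOc1c(OC)cc([C@@H](O)[C@@H](CO)c2cc(C3OCCO3)ccc2F)cc1OC | intermediate
14 | (1S,2R)-2-[5-(1,3-dioxolan-2-yl)-2-fluorophenyl]-1-[3,5-dimethoxy-4-(methoxymethoxy)phenyl]-3-(triphenylmethoxy)propan-1-ol | COCOc1c(OC)cc([C@@H](O)[C@@H](COC(c2ccccc2)(c2ccccc2)c2ccccc2)c2cc(C3OCCO3)ccc2F)cc1OC | intermediate
15 | dilithio derivative of 14: lithium alkoxide lithiated at the ring carbon ortho to fluorine (formed and consumed in step 9) | COCOc1c(OC)cc([C@@H]([O-])[C@@H](COC(c2ccccc2)(c2ccccc2)c2ccccc2)c2cc(C3OCCO3)cc([Li])c2F)cc1OC.[Li+] | intermediate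
16 | C7–C7a aryne lithium alkoxide derived from 15 by loss of LiF (formed and consumed in step 9) | COCOc1c(OC)cc([C@@H]([O-])[C@@H](COC(c2ccccc2)(c2ccccc2)c2ccccc2)C2=CC(C3OCCO3)=CC#C2)cc1OC.[Li+] | intermediate
17 | (2S,3R)-2-[3,5-dimethoxy-4-(methoxymethoxy)phenyl]-5-(1,3-dioxolan-2-yl)-7-lithio-3-[(triphenylmethoxy)methyl]-2,3-dihydrobenzofuran (formed and consumed in step 9) | COCOc1c(OC)cc([C@H]2Oc3c([Li])cc(C4OCCO4)cc3[C@@H]2COC(c2ccccc2)(c2ccccc2)c2ccccc2)cc1OC | intermediate
18 | lithium trimethoxy borate of 17 at C7 (formed and consumed in step 9) | COCOc1c(OC)cc([C@H]2Oc3c([B-](OC)(OC)OC)cc(C4OCCO4)cc3[C@@H]2COC(c2ccccc2)(c2ccccc2)c2ccccc2)cc1OC.[Li+] | intermediate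
19 | (2S,3R)-2-[3,5-dimethoxy-4-(methoxymethoxy)phenyl]-5-(1,3-dioxolan-2-yl)-3-[(triphenylmethoxy)methyl]-2,3-dihydrobenzofuran-7-ol | COCOc1c(OC)cc([C@H]2Oc3c(O)cc(C4OCCO4)cc3[C@@H]2COC(c2ccccc2)(c2ccccc2)c2ccccc2)cc1OC | intermediate
20 | (2S,3R)-2-[3,5-dimethoxy-4-(methoxymethoxy)phenyl]-5-(1,3-dioxolan-2-yl)-7-methoxy-3-[(triphenylmethoxy)methyl]-2,3-dihydrobenzofuran | COCOc1c(OC)cc([C@H]2Oc3c(OC)cc(C4OCCO4)cc3[C@@H]2COC(c2ccccc2)(c2ccccc2)c2ccccc2)cc1OC | intermediate
21 | (2S,3R)-2-[3,5-dimethoxy-4-(methoxymethoxy)phenyl]-3-(hydroxymethyl)-7-methoxy-2,3-dihydrobenzofuran-5-carbaldehyde | COCOc1c(OC)cc([C@H]2Oc3c(OC)cc(C=O)cc3[C@@H]2CO)cc1OC | intermediate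
22 | malonic acid | OC(=O)CC(=O)O | starting material
23 | 2-{[(2S,3R)-2-[3,5-dimethoxy-4-(methoxymethoxy)phenyl]-3-(hydroxymethyl)-7-methoxy-2,3-dihydrobenzofuran-5-yl]methylidene}propanedioic acid (formed and consumed in step 12) | COCOc1c(OC)cc([C@H]2Oc3c(OC)cc(C=C(C(=O)O)C(=O)O)cc3[C@@H]2CO)cc1OC | intermediate
24 | (E)-3-[(2S,3R)-2-[3,5-dimethoxy-4-(methoxymethoxy)phenyl]-3-(hydroxymethyl)-7-methoxy-2,3-dihydrobenzofuran-5-yl]prop-2-enoic acid | COCOc1c(OC)cc([C@H]2Oc3c(OC)cc(/C=C/C(=O)O)cc3[C@@H]2CO)cc1OC | intermediate
25 | (E)-3-[(2S,3R)-2-(4-hydroxy-3,5-dimethoxyphenyl)-3-(hydroxymethyl)-7-methoxy-2,3-dihydrobenzofuran-5-yl]prop-2-enoic acid | COc1cc([C@H]2Oc3c(OC)cc(/C=C/C(=O)O)cc3[C@@H]2CO)cc(OC)c1O | target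

## Step count and least certain steps

Total: 13 steps. Longest linear sequence: 12 steps (steps 1–4 and 6–13 from 1); the syringaldehyde branch (step 5) joins at step 6.

**Step 9 (key step).** The likeliest failure is proton transfer from the amine formed in the metalation to aryllithium 17 before the borate arrives, or intermolecular addition of amide to aryne 16; either gives ring B without the C7 oxygen. Slow lithiation next to fluorine would leave unchanged alkoxide. The fallback sets out from 14 and returns at 21; it oxygenates first and closes the ring second by addition–elimination, which is possible because fluorine is para to the masked formyl group.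
- Metalation of 14 at −78 °C with lithium 2,2,6,6-tetramethylpiperidide in the presence of B(Oi-Pr)3 traps the ortho-fluoro aryllithium before fluoride loss. Peroxide oxidation then should give (1S,2R)-2-[5-(1,3-dioxolan-2-yl)-2-fluoro-3-hydroxyphenyl]-1-[3,5-dimethoxy-4-(methoxymethoxy)phenyl]-3-(triphenylmethoxy)propan-1-ol F1.
- Methylation of the phenol (MeI, K2CO3, acetone) should give (1S,2R)-2-[5-(1,3-dioxolan-2-yl)-2-fluoro-3-methoxyphenyl]-1-[3,5-dimethoxy-4-(methoxymethoxy)phenyl]-3-(triphenylmethoxy)propan-1-ol F2.
- Acetal hydrolysis with pyridinium p-toluenesulfonate in wet acetone, with the trityl ether kept, should give 4-fluoro-3-{(1S,2R)-1-hydroxy-1-[3,5-dimethoxy-4-(methoxymethoxy)phenyl]-3-(triphenylmethoxy)propan-2-yl}-5-methoxybenzaldehyde F3.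
- Intramolecular SNAr of the secondary alkoxide on the fluorine para to the formyl group (Cs2CO3, DMSO, 80 °C) should give (2S,3R)-2-[3,5-dimethoxy-4-(methoxymethoxy)phenyl]-7-methoxy-3-[(triphenylmethoxy)methyl]-2,3-dihydrobenzofuran-5-carbaldehyde F4.
- Detritylation of F4 in aqueous acetic acid gives 21.

**Step 3.** The likeliest failure is slow attack of hydroxide on the tert-butyl ester, or loss of the acetal during the acidification that frees the acid. The fallback sets out from 2 and returns at 5. Palladium-catalysed cyanomethylation of 2 (Me3SiCH2CN, ZnF2, Pd2(dba)3, Xantphos, DMF, 90 °C) should give 2-[5-(1,3-dioxolan-2-yl)-2-fluorophenyl]acetonitrile F5. Nitrile hydrolysis (KOH, EtOH/H2O, reflux), which the acetal tolerates, then gives 5.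

**Step 7.** The likeliest failure is retro-aldol fragmentation of the lithium aldolate of the α-aryl adduct, or epimerisation at its acidic α-carbon, before hydride is delivered. The fallback sets out from 12 and returns at 13. Hydrolysis with LiOH/H2O2 (THF/H2O, 0 °C), where the weakly basic hydroperoxide attacks the exocyclic carbonyl, should give (2S,3S)-2-[5-(1,3-dioxolan-2-yl)-2-fluorophenyl]-3-[3,5-dimethoxy-4-(methoxymethoxy)phenyl]-3-hydroxypropanoic acid F6. Reduction of the acid with BH3·SMe2 (THF, 0 °C → rt) then gives 13 under non-basic conditions.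

**Step 12.** The likeliest failure is incomplete decarboxylation, or acylation of the free primary hydroxyl by malonic acid in hot pyridine. The fallback sets out from 21 and returns at 24. A Horner–Wadsworth–Emmons reaction at room temperature (triethyl phosphonoacetate, LiCl, DBU, MeCN) should give ethyl (E)-3-[(2S,3R)-2-[3,5-dimethoxy-4-(methoxymethoxy)phenyl]-3-(hydroxymethyl)-7-methoxy-2,3-dihydrobenzofuran-5-yl]prop-2-enoate F7. Saponification with LiOH in THF/H2O then gives 24.

## Further compounds

F1 | step 9 | (1S,2R)-2-[5-(1,3-dioxolan-2-yl)-2-fluoro-3-hydroxyphenyl]-1-[3,5-dimethoxy-4-(methoxymethoxy)phenyl]-3-(triphenylmethoxy)propan-1-ol | COCOc1c(OC)cc([C@@H](O)[C@@H](COC(c2ccccc2)(c2ccccc2)c2ccccc2)c2cc(C3OCCO3)cc(O)c2F)cc1OC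
F2 | step 9 | (1S,2R)-2-[5-(1,3-dioxolan-2-yl)-2-fluoro-3-methoxyphenyl]-1-[3,5-dimethoxy-4-(methoxymethoxy)phenyl]-3-(triphenylmethoxy)propan-1-ol | COCOc1c(OC)cc([C@@H](O)[C@@H](COC(c2ccccc2)(c2ccccc2)c2ccccc2)c2cc(C3OCCO3)cc(OC)c2F)cc1OC
F3 | step 9 | 4-fluoro-3-{(1S,2R)-1-hydroxy-1-[3,5-dimethoxy-4-(methoxymethoxy)phenyl]-3-(triphenylmethoxy)propan-2-yl}-5-methoxybenzaldehyde | COCOc1c(OC)cc([C@@H](O)[C@@H](COC(c2ccccc2)(c2ccccc2)c2ccccc2)c2cc(C=O)cc(OC)c2F)cc1OC
F4 | step 9 | (2S,3R)-2-[3,5-dimethoxy-4-(methoxymethoxy)phenyl]-7-methoxy-3-[(triphenylmethoxy)methyl]-2,3-dihydrobenzofuran-5-carbaldehyde | COCOc1c(OC)cc([C@H]2Oc3c(OC)cc(C=O)cc3[C@@H]2COC(c2ccccc2)(c2ccccc2)c2ccccc2)cc1OC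
F5 | step 3 | 2-[5-(1,3-dioxolan-2-yl)-2-fluorophenyl]acetonitrile | N#CCc1cc(C2OCCO2)ccc1F
F6 | step 7 | (2S,3S)-2-[5-(1,3-dioxolan-2-yl)-2-fluorophenyl]-3-[3,5-dimethoxy-4-(methoxymethoxy)phenyl]-3-hydroxypropanoic acid | COCOc1c(OC)cc([C@@H](O)[C@@H](C(=O)O)c2cc(C3OCCO3)ccc2F)cc1OC
F7 | step 12 | ethyl (E)-3-[(2S,3R)-2-[3,5-dimethoxy-4-(methoxymethoxy)phenyl]-3-(hydroxymethyl)-7-methoxy-2,3-dihydrobenzofuran-5-yl]prop-2-enoate | COCOc1c(OC)cc([C@H]2Oc3c(OC)cc(/C=C/C(=O)OCC)cc3[C@@H]2CO)cc1OC
A1 | alternative 1 | (2S,3R)-3-(tert-butyldimethylsilyloxymethyl)-2-(3,5-dimethoxy-4-triisopropylsilyloxyphenyl)-7-methoxy-2,3-dihydrobenzofuran-5-ol | COc1cc([C@H]2Oc3c(OC)cc(O)cc3[C@@H]2CO[Si](C)(C)C(C)(C)C)cc(OC)c1O[Si](C(C)C)(C(C)C)C(C)C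
A2 | alternative 1 | pentacarbonyl{[(1S,2R)-2-(tert-butyldimethylsilyloxymethyl)-1-(3,5-dimethoxy-4-triisopropylsilyloxyphenyl)but-3-yn-1-yloxy](1-methoxyvinyl)carbene}chromium | COc1cc([C@@H](OC(=[Cr](=C=O)(=C=O)(=C=O)(=C=O)=C=O)C(OC)=C)[C@@H](CO[Si](C)(C)C(C)(C)C)C#C)cc(OC)c1O[Si](C(C)C)(C(C)C)C(C)C
A3 | alternative 1 | (1S,2R)-2-(tert-butyldimethylsilyloxymethyl)-1-(3,5-dimethoxy-4-triisopropylsilyloxyphenyl)but-3-yn-1-ol | COc1cc([C@@H](O)[C@@H](CO[Si](C)(C)C(C)(C)C)C#C)cc(OC)c1O[Si](C(C)C)(C(C)C)C(C)C
A4 | alternative 2 | methyl (2S,3S)-5-bromo-2-(3,5-dimethoxy-4-methylsulfonyloxyphenyl)-7-methoxy-2,3-dihydrobenzofuran-3-carboxylate (trans) | COc1cc([C@H]2Oc3c(OC)cc(Br)cc3[C@@H]2C(=O)OC)cc(OC)c1OS(C)(=O)=O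
A5 | alternative 2 | (2S)-6-bromo-2-(3,5-dimethoxy-4-methylsulfonyloxyphenyl)-8-methoxychroman-4-one | COc1cc([C@@H]2CC(=O)c3cc(Br)cc(OC)c3O2)cc(OC)c1OS(C)(=O)=O
A6 | alternative 3 | methyl (2S,3R)-2-(4-benzyloxy-3,5-dimethoxyphenyl)-7-bromo-3-(tert-butyldimethylsilyloxymethyl)-2,3-dihydrobenzofuran-5-carboxylate | COc1cc([C@H]2Oc3c(Br)cc(C(=O)OC)cc3[C@@H]2CO[Si](C)(C)C(C)(C)C)cc(OC)c1OCc1ccccc1
A7 | alternative 3 | (4R,5S)-5-(4-benzyloxy-3,5-dimethoxyphenyl)-4-(tert-butyldimethylsilyloxymethyl)-2-(trimethylsilyloxy)-4,5-dihydrofuran | COc1cc([C@H]2OC(O[Si](C)(C)C)=C[C@@H]2CO[Si](C)(C)C(C)(C)C)cc(OC)c1OCc1ccccc1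
A8 | alternative 3 | methyl 3-bromo-2-oxo-2H-pyran-5-carboxylate (methyl 3-bromocoumalate) | COC(=O)C1=COC(=O)C(Br)=C1
A9 | alternative 3 | (4R,5S)-5-(4-benzyloxy-3,5-dimethoxyphenyl)-4-(tert-butyldimethylsilyloxymethyl)dihydrofuran-2(3H)-one | COc1cc([C@H]2OC(=O)C[C@@H]2CO[Si](C)(C)C(C)(C)C)cc(OC)c1OCc1ccccc1
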